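**Retrosynthetic overview**
- The ester is cut to (2R,3S,4S)-lariciresinol and (R)-2-methylbutanoic acid, joined last by a chemoselective Mitsunobu esterification of the primary alcohol.
- The oxolane, the only ring of the target, is made in one (3+2) cycloaddition: its C2(aryl)–O1–C5H2 unit is a non-stabilised carbonyl ylide and its C3–C4 bond is the C=C of a butenolide.
- Enabling feature: oxolane C3 carries a one-carbon oxygenated arm and C4 a benzylic carbon, cis to each other. Tied together as C3–C(=O)–O–CH(Ar)–C4 they form a γ-aryl butenolide: the lactone activates the alkene and locks the cis relation, and its (R)-γ-carbon (the later benzylic CH2) steers the ylide to one face. The electron-rich 4-oxygenated aryl group on C2 polarises the ylide for the required regiochemistry.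
- One hydrogenolysis then erases the γ-stereocentre by cleaving the lactone C–O bond and removes both benzyl ethers; borane reduction of the acid gives the hydroxymethyl arm.
- Ring order: temporary butenolide first, oxolane second (key step), lactone ring opened afterwards.

Key step: step 5

Remark: O-benzylvanillin, methyl propiolate, (trimethylsilyl)methanol and (R)-2-methylbutanoic acid are taken as commercial.
Remark: the (R,R)-ProPhenol/Me2Zn catalyst is assumed to deliver the (S)-propargylic alcohol from this aldehyde; if the opposite sense is found, the (S,S)-ligand is used with no other change.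

**Step 1**
Reactants: 1 4-(benzyloxy)-3-methoxybenzaldehyde (O-benzylvanillin); 2 methyl propiolate
Product: 3 methyl (4S)-4-[4-(benzyloxy)-3-methoxyphenyl]-4-hydroxybut-2-ynoate
Conditions: 2 (3 equiv), Me2Zn (3 equiv), (R,R)-ProPhenol (10 mol%), Ph3P=O (20 mol%), toluene, 4 °C; aq. NH4Cl
Reagents that add atoms: none
Why: Dinuclear-zinc (ProPhenol) catalysed enantioselective alkynylation of an aryl aldehyde with the zinc acetylide of 2; the chiral Zn2 pocket selects one aldehyde face and sets the (S)-carbinol carbon, the only stereocentre of the dipolarophile.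

**Step 2**
Reactants: 3
Product: 5 (5R)-5-[4-(benzyloxy)-3-methoxyphenyl]furan-2(5H)-one, via Z-hydroxy enoate 4 (not isolated)
Conditions: H2 (1 atm), Lindlar catalyst, quinoline, EtOAc, rt; filter; PPTS (5 mol%), CH2Cl2, rt
Reagents that add atoms: none
Why: Lindlar semihydrogenation is syn and should stop at the (Z)-enoate, whose γ-hydroxyl then lactonises under mild acid without any base, so the benzylic centre is carried over unchanged (the S to R change of descriptor is only a CIP priority switch).

**Step 3**
Reactants: 1 4-(benzyloxy)-3-methoxybenzaldehyde; 6 (trimethylsilyl)methanol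
Product: 7 1-(benzyloxy)-4-{bis[(trimethylsilyl)methoxy]methyl}-2-methoxybenzene
Conditions: 6 (3 equiv), p-TsOH·H2O (2 mol%), toluene, reflux, Dean–Stark; Et3N, then removal of excess 6 in vacuo
Reagents that add atoms: none
Why: Acid-catalysed acetalisation of an aromatic aldehyde with a primary alcohol, driven by azeotropic removal of water; no stereocentre is formed.

**Step 4**
Reactants: 7
Product: 8 1-(benzyloxy)-4-{chloro[(trimethylsilyl)methoxy]methyl}-2-methoxybenzene (racemic α-chloro ether; moisture-sensitive and used crude at once)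
Conditions: AcCl (1.3 equiv), SOCl2 (2 mol%), CH2Cl2, 0 °C to rt; volatiles removed in vacuo
Reagents that add atoms: acetyl chloride CC(=O)Cl
Why: Acyl chloride cleavage of an acetal to the α-chloro ether, the standard preparation of α-chlorobenzyl ethers, helped here by the 4-alkoxyaryl group that stabilises the oxocarbenium intermediate; the new centre is racemic, which is without consequence because this carbon becomes trigonal in the ylide.

**Step 5**
Reactants: 8 α-chloro ether; 5 (5R)-5-[4-(benzyloxy)-3-methoxyphenyl]furan-2(5H)-one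
Product: 10 (3R,3aS,6R,6aR)-3,6-bis[4-(benzyloxy)-3-methoxyphenyl]tetrahydro-1H,3H-furo[3,4-c]furan-1-one, via carbonyl ylide 9 (not isolated)
Conditions: 8 (2 equiv), 5 (1 equiv), CsF (2.2 equiv, added in portions), MeCN, 0 °C to rt
Reagents that add atoms: none
Why: Chloride loss from 8 gives an α-silyl oxocarbenium ion, and fluoride attack on silicon (1,3-elimination) unmasks the non-stabilised carbonyl ylide 9, which adds across the C=C of 5 in a concerted, asynchronous, ylide-HOMO/enoate-LUMO controlled 1,3-dipolar cycloaddition. The closest known reaction type is the fluoride-induced formation of non-stabilised carbonyl ylides from silylmethyl α-chloroalkyl ethers and their (3+2) addition to acrylates, fumarates and maleimides. The oxolane ring is closed intermolecularly by suprafacial formation of both C–C bonds (CH2 to the β-carbon, ArCH to the α-carbon), so the cis ring fusion, i.e. the later 3,4-cis relation, is dictated by the Z-alkene held in the lactone ring. The two ring-fusion stereocentres follow from attack on the face of 5 anti to its γ-aryl group (control by the (R)-γ-carbon), and the aryl-bearing carbon follows from the exo approach of the E (W-shaped) ylide, whose oxygen and aryl group point away from the lactone, which places that aryl group on the convex face, trans to the lactone carbonyl carbon. The step needs regioselectivity, secured by the 4-benzyloxy-3-methoxyphenyl group, which stabilises positive charge on its own carbon and leaves the nucleophilic terminus at CH2, matched to the electrophilic β-carbon; it also needs 5 to stay enantiopure, which the low solubility of CsF in MeCN and the excess of 8 (fluoride is consumed at silicon as it dissolves) should secure.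

**Step 6**
Reactants: 10
Product: 11 (2R,3R,4S)-2-(4-hydroxy-3-methoxyphenyl)-4-[(4-hydroxy-3-methoxyphenyl)methyl]oxolane-3-carboxylic acid
Conditions: H2 (1 atm), 10% Pd/C, EtOAc–EtOH 1:1, rt, monitored and stopped at full conversion; filtration through Celite
Reagents that add atoms: none
Why: Heterogeneous Pd-catalysed hydrogenolysis cleaves the two aryl benzyl ethers and the benzylic C–O bond of the lactone, which has a carboxylate leaving group (para-hydroxybenzylic once the phenol is free) and should therefore go much faster than the benzylic ether C–O bond of the oxolane; the auxiliary γ-stereocentre becomes CH2 and the three ring stereocentres are untouched.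

**Step 7**
Reactants: 11
Product: 12 4-{[(3S,4S,5R)-5-(4-hydroxy-3-methoxyphenyl)-4-(hydroxymethyl)oxolan-3-yl]methyl}-2-methoxyphenol ((2R,3S,4S)-lariciresinol, the enantiomer of the common (+)-form)
Conditions: BH3·THF (5 equiv), THF, 0 °C to rt; MeOH, then H2O
Reagents that add atoms: none
Why: Borane reduction of a carboxylic acid to the primary alcohol via the acyloxyborane proceeds under neutral conditions, so neither the α-carbon of the acid nor the acid-labile 2-aryl oxolane should epimerise.

**Step 8**
Reactants: 12 (2R,3S,4S)-lariciresinol; 13 (2R)-2-methylbutanoic acid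
Product: 14 [(2R,3S,4S)-2-(4-hydroxy-3-methoxyphenyl)-4-[(4-hydroxy-3-methoxyphenyl)methyl]oxolan-3-yl]methyl (2R)-2-methylbutanoate (CNP0315069.1)
Conditions: 13 (1.1 equiv), PPh3 (1.2 equiv), DIAD (1.2 equiv), THF, 0 °C to rt
Reagents that add atoms: none
Why: Mitsunobu esterification activates only the aliphatic primary alcohol as its alkoxyphosphonium ion, and the carboxylate (far more acidic than the phenols) is the nucleophile, so the ester should form without phenol protection; the acid is never turned into an acyl donor, so its α-stereocentre is not at risk, and no stereocentre of the alcohol is involved.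

**Compound list**
1 | 4-(benzyloxy)-3-methoxybenzaldehyde | O=Cc1ccc(OCc2ccccc2)c(OC)c1 | starting material
2 | methyl propiolate | C#CC(=O)OC | starting material
3 | methyl (4S)-4-[4-(benzyloxy)-3-methoxyphenyl]-4-hydroxybut-2-ynoate | COC(=O)C#C[C@@H](O)c1ccc(OCc2ccccc2)c(OC)c1 | intermediate
4 | methyl (2Z,4R)-4-[4-(benzyloxy)-3-methoxyphenyl]-4-hydroxybut-2-enoate | COC(=O)/C=C\[C@@H](O)c1ccc(OCc2ccccc2)c(OC)c1 | intermediate (not isolated)
5 | (5R)-5-[4-(benzyloxy)-3-methoxyphenyl]furan-2(5H)-one | O=C1C=C[C@H](c2ccc(OCc3ccccc3)c(OC)c2)O1 | intermediate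
6 | (trimethylsilyl)methanol | C[Si](C)(C)CO | starting material
7 | 1-(benzyloxy)-4-{bis[(trimethylsilyl)methoxy]methyl}-2-methoxybenzene | COc1cc(C(OC[Si](C)(C)C)OC[Si](C)(C)C)ccc1OCc1ccccc1 | intermediate
8 | 1-(benzyloxy)-4-{chloro[(trimethylsilyl)methoxy]methyl}-2-methoxybenzene (racemic) | COc1cc(C(Cl)OC[Si](C)(C)C)ccc1OCc1ccccc1 | intermediate
9 | carbonyl ylide, [4-(benzyloxy)-3-methoxybenzylidene]oxonium methylide | [CH2-][O+]=Cc1ccc(OCc2ccccc2)c(OC)c1 | intermediate (not isolated)
10 | (3R,3aS,6R,6aR)-3,6-bis[4-(benzyloxy)-3-methoxyphenyl]tetrahydro-1H,3H-furo[3,4-c]furan-1-one | O=C3[C@@H]1[C@H]([C@H](c2ccc(OCc4ccccc4)c(OC)c2)O3)CO[C@H]1c1ccc(OCc2ccccc2)c(OC)c1 | intermediate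
11 | (2R,3R,4S)-2-(4-hydroxy-3-methoxyphenyl)-4-[(4-hydroxy-3-methoxyphenyl)methyl]oxolane-3-carboxylic acid | OC(=O)[C@@H]1[C@H](Cc2ccc(O)c(OC)c2)CO[C@H]1c1ccc(O)c(OC)c1 | intermediate
12 | (2R,3S,4S)-lariciresinol | OC[C@@H]1[C@H](Cc2ccc(O)c(OC)c2)CO[C@H]1c1ccc(O)c(OC)c1 | intermediate
13 | (2R)-2-methylbutanoic acid | CC[C@@H](C)C(=O)O | starting material
14 | [(2R,3S,4S)-2-(4-hydroxy-3-methoxyphenyl)-4-[(4-hydroxy-3-methoxyphenyl)methyl]oxolan-3-yl]methyl (2R)-2-methylbutanoate | CC[C@@H](C)C(=O)OC[C@@H]1[C@H](Cc2ccc(O)c(OC)c2)CO[C@H]1c1ccc(O)c(OC)c1 | target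

**Step count and risks**
Total steps: 8. Longest linear sequence: 6 (steps 1, 2, 5, 6, 7, 8 from compound 1).

Steps most likely to fail:

1. Step 5. Fluoride-mediated enolisation of butenolide 5 may racemise its γ-aryl centre faster than the ylide is trapped, so that facial control and enantiopurity are lost; incomplete exo selectivity at the aryl-bearing carbon is a lesser concern. The fallback uses auxiliary control with late introduction of the aryl group and sets out from 8. Under the step-5 conditions 8 is added to commercial (5R)-5-[(1R,2S,5R)-menthyloxy]furan-2(5H)-one (O=C1C=C[C@H](O[C@@H]2C[C@H](C)CC[C@H]2C(C)C)O1), a dipolarophile of fixed configuration that is attacked anti to its alkoxy group, to give the menthyloxy cycloadduct F1. Aqueous acid (TFA–H2O, rt) should hydrolyse the acetal to the lactol F2 with release of menthol. 4-(Benzyloxy)-3-methoxyphenylmagnesium bromide (3 equiv, THF, −40 °C) adds to the open aldehyde form, and acidification closes the γ-aryl lactone F3 as a mixture of epimers at the new benzylic carbon. Both epimers converge under the step-6 conditions, because that carbon becomes CH2, and the route is rejoined at 11.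

2. Step 6. Over-reduction may occur, i.e. hydrogenolytic opening of the oxolane at its benzylic C2–O bond during the time needed to cleave the lactone C–O bond. The fallback removes the lactone oxygen by a radical path and sets out from 10. LiAlH4 (THF, 0 °C) should give the diol F4. The primary hydroxyl is esterified selectively with 13 (EDC·HCl, cat. DMAP, CH2Cl2, −20 °C) to give the hydroxy ester F5. The remaining secondary benzylic alcohol is converted into the O-phenyl thionocarbonate F6 (PhOC(S)Cl, pyridine, CH2Cl2) and removed by Barton–McCombie reduction (Bu3SnH, AIBN, toluene, 80 °C) to give the dibenzyl ether of the target F7. A short hydrogenolysis (H2, Pd/C, EtOAc, rt) that only has to cleave the two aryl benzyl ethers returns to the route at 14.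

3. Step 8. The phenols may compete (aryl ether formation and oligomers), and displacement at the β-branched primary carbinol may be slow. The fallback is exhaustive acylation followed by chemoselective aminolysis and sets out from 12. 13 (3.5 equiv), EDC·HCl and DMAP in CH2Cl2 should give the tris(2-methylbutanoate) F8. Pyrrolidine (2.2 equiv, CH2Cl2, 0 °C) should cleave the two aryl esters much faster than the alkyl ester, returning to the route at 14.

**Further compounds**
F1 | step 5 | (3R,3aS,6R,6aR)-6-[4-(benzyloxy)-3-methoxyphenyl]-3-{[(1R,2S,5R)-2-isopropyl-5-methylcyclohexyl]oxy}tetrahydro-1H,3H-furo[3,4-c]furan-1-one | O=C3[C@@H]1[C@H]([C@H](O[C@@H]2C[C@H](C)CC[C@H]2C(C)C)O3)CO[C@H]1c1ccc(OCc2ccccc2)c(OC)c1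
F2 | step 5 | (3aS,6R,6aR)-6-[4-(benzyloxy)-3-methoxyphenyl]-3-hydroxytetrahydro-1H,3H-furo[3,4-c]furan-1-one (anomer mixture) | O=C3[C@@H]1[C@H](C(O)O3)CO[C@H]1c1ccc(OCc2ccccc2)c(OC)c1
F3 | step 5 | (3aS,6R,6aR)-3,6-bis[4-(benzyloxy)-3-methoxyphenyl]tetrahydro-1H,3H-furo[3,4-c]furan-1-one (both C3 epimers) | O=C3[C@@H]1[C@H](C(c2ccc(OCc4ccccc4)c(OC)c2)O3)CO[C@H]1c1ccc(OCc2ccccc2)c(OC)c1
F4 | step 6 | (R)-[4-(benzyloxy)-3-methoxyphenyl]{(3S,4S,5R)-5-[4-(benzyloxy)-3-methoxyphenyl]-4-(hydroxymethyl)oxolan-3-yl}methanol | OC[C@@H]1[C@H]([C@@H](O)c2ccc(OCc3ccccc3)c(OC)c2)CO[C@H]1c1ccc(OCc2ccccc2)c(OC)c1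
F5 | step 6 | primary (2R)-2-methylbutanoate of F4 | CC[C@@H](C)C(=O)OC[C@@H]1[C@H]([C@@H](O)c2ccc(OCc3ccccc3)c(OC)c2)CO[C@H]1c1ccc(OCc2ccccc2)c(OC)c1
F6 | step 6 | O-phenyl thionocarbonate of F5 | CC[C@@H](C)C(=O)OC[C@@H]1[C@H]([C@@H](OC(=S)Oc2ccccc2)c2ccc(OCc3ccccc3)c(OC)c2)CO[C@H]1c1ccc(OCc2ccccc2)c(OC)c1
F7 | step 6 | O,O'-dibenzyl ether of 14 | CC[C@@H](C)C(=O)OC[C@@H]1[C@H](Cc2ccc(OCc3ccccc3)c(OC)c2)CO[C@H]1c1ccc(OCc2ccccc2)c(OC)c1
F8 | step 8 | tris[(2R)-2-methylbutanoate] of 12 | CC[C@@H](C)C(=O)OC[C@@H]1[C@H](Cc2ccc(OC(=O)[C@H](C)CC)c(OC)c2)CO[C@H]1c1ccc(OC(=O)[C@H](C)CC)c(OC)c1
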